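Ring A (C1–C5, C10; labdane numbering) is disconnected across its two "para" bonds, C1–C2 and C5–C10, into a C2=C3–C4=C5 diene and a C1=C10 dienophile joined by C6–C9, the future ring B. The dienophile is an α-methylene δ-lactone in which C20 and C12 are tied by a temporary ring that activates C1=C10 and relays the C9 stereocentre; the 2-(methoxycarbonyl)diene is stored as a cyclobutene. Heating the precursor releases the diene by 4π ring opening, and an intramolecular Diels–Alder reaction closes rings A and B at once. The C3=C4 enoate then allows reductive methylation at C4, and the lactone is unravelled to the C20 acetate and the butenolide side chain.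

Key step: step 6

Remark (assumption on the chemistry): labdane numbering is used in names and explanations. Every intermediate that carries the cyclobutene is racemic or a mixture of epimers at the cyclobutene sp3 carbon (the future C5); this is harmless because that carbon becomes sp2 in step 6. Unnumbered reagents are taken as commercial.

Step 1
Reactants: 1 2,3-dibromoprop-1-ene; 2 allylmagnesium bromide
Product: 3 2-bromohexa-1,5-diene
Conditions: Et2O, 0 °C to rt
Reagents that add atoms: none
Why: Allyl–allyl coupling by SN2 (or degenerate SN2') displacement of the allylic bromide of 1 by the Grignard reagent; the vinylic C–Br bond should not react under these conditions.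

Step 2
Reactants: 3 2-bromohexa-1,5-diene; 4 methyl propiolate
Product: 5 methyl 4-(3-bromobut-3-en-1-yl)cyclobut-1-ene-1-carboxylate (racemic)
Conditions: EtAlCl2 (1 equiv), CH2Cl2, 25 °C, excess 3
Reagents that add atoms: none
Why: Snider-type Lewis-acid-promoted [2+2] cycloaddition of a propiolate with a monosubstituted alkene: the terminal alkene carbon bonds to the propiolate β-carbon and the internal carbon to the α-carbon, which places the side chain on the sp3 ring carbon next to the ester-bearing sp2 carbon; the 2-bromoalkene is a much poorer nucleophile and should stay a spectator, and the new stereocentre is erased in step 6.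

Step 3
Reactants: 5 methyl 4-(3-bromobut-3-en-1-yl)cyclobut-1-ene-1-carboxylate
Product: 6 methyl 4-[3-(4,4,5,5-tetramethyl-1,3,2-dioxaborolan-2-yl)but-3-en-1-yl]cyclobut-1-ene-1-carboxylate (racemic)
Conditions: B2pin2, PdCl2(PPh3)2 (cat.), PPh3, KOPh, toluene, 50 °C
Reagents that add atoms: bis(pinacolato)diboron CC1(C)OB(OC1(C)C)B1OC(C)(C)C(C)(C)O1
Why: Miyaura borylation of a 1-alkenyl bromide; transmetalation to boron should outrun carbopalladation of the cyclobutene because its β-carbon is out of reach of the alkenylpalladium centre and the nearer alkene carbon is fully substituted.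

Step 4
Reactants: 6 alkenylboronate; 7 5,6-dihydro-2H-pyran-2-one
Product: 8 methyl 4-{3-[(4R)-2-oxooxan-4-yl]but-3-en-1-yl}cyclobut-1-ene-1-carboxylate (epimers at the cyclobutene carbon)
Conditions: [Rh(cod)Cl]2 (cat.), (R)-BINAP, aq. K3PO4, dioxane/H2O 10:1, 60 °C; acidic work-up
Reagents that add atoms: none
Why: Hayashi–Miyaura rhodium-catalysed asymmetric 1,4-addition of an alkenylboronate to a cyclic (Z)-enoate; the BINAP–Rh complex selects the enoate face and sets C9 [(4R) in the lactone, with (R)-BINAP chosen on the established facial model for cyclic enones and lactones], the α-substituted cyclobutene ester is too hindered to compete as acceptor, and any ring-opened hydroxy acid relactonises on work-up.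

Step 5
Reactants: 8 (4R)-lactone
Product: 12 methyl 4-{3-[(4S)-3-methylidene-2-oxooxan-4-yl]but-3-en-1-yl}cyclobut-1-ene-1-carboxylate, via lithium enolate 9 (not isolated), via Mannich base 10 (not isolated), via ammonium iodide 11 (not isolated)
Conditions: LiN(iPr)2, THF, −78 °C; CH2=NMe2+ I−, −78 °C to rt; then MeI, rt; then aq. NaHCO3, rt
Reagents that add atoms: N,N-dimethylmethyleneiminium iodide (Eschenmoser's salt) C=[N+](C)C.[I-]
Why: Kinetic enolisation of the lactone α-CH2 (C10), Mannich reaction with Eschenmoser's salt, N-methylation and E1cB (Hofmann-type) elimination install the C1 methylene (α-methylenation of a lactone); the cyclobutene ester has no α-hydrogen, C9 is not touched (its descriptor changes only through the priority rules), and the mild bicarbonate step should avoid migration of the new double bond.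

Step 6
Reactants: 12 α-methylene lactone with cyclobutene ester
Product: 14 tricyclic lactone ester (methyl 13,14,15,16,18-pentanorlabda-3,8(17)-dien-20,12-olid-19-oate; H-5 α; H-9 α; C20 β on C10), via dienyl lactone 13 (not isolated)
Conditions: degassed o-xylene (0.005 M), BHT (cat.), sealed tube, 150 °C
Reagents that add atoms: none
Why: On heating, the cyclobutene undergoes conrotatory 4π-electrocyclic ring opening (strain release) across its C2–C5 σ-bond with the C6 chain rotating outward, so that the (2Z)-dienoate 13 forms with the tether on the outside of the C2=C3–C4=C5 diene, and this diene at once adds suprafacially to the C1=C10 α-methylene lactone in a type 1 intramolecular Diels–Alder reaction that makes C1–C2 and C5–C10. The closest known reaction types are cyclobutene (and benzocyclobutene) ring-opening/Diels–Alder cascades and the intramolecular Diels–Alder reaction of 1,7,9-decatrienes that carry the activating carbonyl on the inner dienophile carbon. Ring A (C1–C5, C10) is closed by the [4+2] cycloaddition itself as a cyclohexene with the C3=C4 double bond, and ring B (C5–C10) is closed in the fused mode through the four-carbon tether C6–C9 by the C5–C10 bond. C10 is controlled by C9: the diene hangs from C8 and can reach only the face of C1=C10 that is syn to C8 (new C5–C10 bond axial, C8 equatorial on the lactone ring), which places C20 β and H-9 α as in the target. C5 is controlled by the endo orientation of the lactone carbonyl C20 under the diene, which is the transition state with the tether exo and gives the trans fusion of rings A and B (H-5 α). The step needs endo over exo selectivity and ring closure faster than diene dimerisation; the rigid s-cis α-methylene lactone, the release of the diene only in the presence of its tethered partner and high dilution should secure both.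

Step 7
Reactants: 14 tricyclic lactone ester
Product: 16 methyl 13,14,15,16-tetranorlabd-8(17)-en-20,12-olid-19-oate (4α-methyl; 4β-CO2Me; H-5 α; H-9 α), via lithium ester enolate 15 (not isolated)
Conditions: LiBH(sBu)3 (1.1 equiv), THF, −78 °C; then MeI, DMPU, −78 to −20 °C
Reagents that add atoms: iodomethane CI
Why: Conjugate hydride addition of LiBH(sBu)3 to the C3=C4 enoate followed by C-methylation of the enolate in the same flask (reductive alkylation of an enoate); iodomethane should approach C4 from the α face, anti to the axial C20 carbonyl carbon on C10, which gives 4α-methyl and 4β (axial) CO2Me, and the hindered, non-enolisable lactone should survive at −78 °C.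

Step 8
Reactants: 16 C4-methylated lactone ester
Product: 18 methyl 12,20-epoxy-13,14,15,16-tetranorlabd-8(17)-en-19-oate (cyclic ether), via lactol 17 (not isolated)
Conditions: iBu2AlH (1.3 equiv), CH2Cl2, −78 °C; then Et3SiH, BF3·OEt2, −78 to −20 °C
Reagents that add atoms: none
Why: The δ-lactone should be reduced by iBu2AlH at −78 °C ahead of the hindered axial C19 ester; BF3·OEt2 ionises the lactol to a C20 oxocarbenium ion (no enolisable α-hydrogen, C10 being quaternary) that Et3SiH reduces (ionic deoxygenation of a lactol to a cyclic ether), which should leave the exocyclic alkene untouched at low temperature.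

Step 9
Reactants: 18 cyclic ether
Product: 19 methyl 20-acetoxy-12-iodo-13,14,15,16-tetranorlabd-8(17)-en-19-oate
Conditions: AcCl, NaI, 2,6-di-tert-butyl-4-methylpyridine (cat.), MeCN, 0 °C to rt
Reagents that add atoms: acetyl chloride CC(Cl)=O; sodium iodide [Na+].[I-]
Why: Cleavage of a cyclic ether by acetyl iodide made in situ: O-acetylation gives an oxonium ion that iodide opens by SN2 attack at the unhindered C12 and not at neopentyl C20, so the C20 acetate and the C12 iodide arise together and C20–OH, which could lactonise onto C19, is never free; the hindered pyridine traps HI and protects the 8(17)-alkene.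

Step 10
Reactants: 19 iodo acetate; 20 3-bromofuran-2(5H)-one
Product: 22 methyl 20-acetoxylabda-8(17),13-dien-16,15-olid-19-oate (CNP0104712.1), via alkylzinc iodide 21 (not isolated)
Conditions: Zn dust (activated with TMSCl and 1,2-dibromoethane), DMA, 40 °C; then 20, Pd(OAc)2 (cat.), SPhos, THF, rt
Reagents that add atoms: none
Why: Zinc insertion into the primary iodide gives an ester-tolerant alkylzinc iodide, and a Negishi sp3–sp2 coupling with the α-bromobutenolide forges C12–C13 with the butenolide double bond already in place; SPhos should hold back β-hydride elimination.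

Compound list
1 | 2,3-dibromoprop-1-ene | C=C(Br)CBr | starting material
2 | allylmagnesium bromide | C=CC[Mg]Br | starting material
3 | 2-bromohexa-1,5-diene | C=CCCC(Br)=C | intermediate
4 | methyl propiolate | C#CC(=O)OC | starting material
5 | methyl 4-(3-bromobut-3-en-1-yl)cyclobut-1-ene-1-carboxylate (racemic) | COC(=O)C1=CCC1CCC(Br)=C | intermediate
6 | methyl 4-[3-(4,4,5,5-tetramethyl-1,3,2-dioxaborolan-2-yl)but-3-en-1-yl]cyclobut-1-ene-1-carboxylate (racemic) | COC(=O)C1=CCC1CCC(=C)B1OC(C)(C)C(C)(C)O1 | intermediate
7 | 5,6-dihydro-2H-pyran-2-one | O=C1C=CCCO1 | starting material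
8 | methyl 4-{3-[(4R)-2-oxooxan-4-yl]but-3-en-1-yl}cyclobut-1-ene-1-carboxylate | O=C1C[C@@H](CCO1)C(=C)CCC1CC=C1C(=O)OC | intermediate
9 | lithium enolate of lactone 8 | [Li]OC1=C[C@@H](CCO1)C(=C)CCC1CC=C1C(=O)OC | intermediate
10 | methyl 4-{3-[(4R)-3-[(dimethylamino)methyl]-2-oxooxan-4-yl]but-3-en-1-yl}cyclobut-1-ene-1-carboxylate (Mannich base, both C3 epimers of the lactone) | CN(C)CC1C(=O)OCC[C@H]1C(=C)CCC1CC=C1C(=O)OC | intermediate
11 | N-methyl trimethylammonium iodide of Mannich base 10 | C[N+](C)(C)CC1C(=O)OCC[C@H]1C(=C)CCC1CC=C1C(=O)OC.[I-] | intermediate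
12 | methyl 4-{3-[(4S)-3-methylidene-2-oxooxan-4-yl]but-3-en-1-yl}cyclobut-1-ene-1-carboxylate | C=C1C(=O)OCC[C@H]1C(=C)CCC1CC=C1C(=O)OC | intermediate
13 | methyl (2Z)-2-ethenyl-6-[(4S)-3-methylidene-2-oxooxan-4-yl]hepta-2,6-dienoate | C=C/C(C(=O)OC)=C/CCC(=C)[C@@H]1CCOC(=O)C1=C | intermediate
14 | methyl 13,14,15,16,18-pentanorlabda-3,8(17)-dien-20,12-olid-19-oate (H-5 α, H-9 α, C20 β) | COC(=O)C1=CCC[C@]23C(=O)OCC[C@H]2C(=C)CC[C@@H]13 | intermediate
15 | lithium ester enolate at C4/C19 from 14 | COC(O[Li])=C1CCC[C@]23C(=O)OCC[C@H]2C(=C)CC[C@@H]13 | intermediate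
16 | methyl 13,14,15,16-tetranorlabd-8(17)-en-20,12-olid-19-oate (4α-methyl, 4β-CO2Me) | COC(=O)[C@@]1(C)CCC[C@]23C(=O)OCC[C@H]2C(=C)CC[C@@H]13 | intermediate
17 | methyl 12,20-epoxy-20-hydroxy-13,14,15,16-tetranorlabd-8(17)-en-19-oate (lactol, both C20 epimers) | COC(=O)[C@@]1(C)CCC[C@]23C(O)OCC[C@H]2C(=C)CC[C@@H]13 | intermediate
18 | methyl 12,20-epoxy-13,14,15,16-tetranorlabd-8(17)-en-19-oate | COC(=O)[C@@]1(C)CCC[C@]23COCC[C@H]2C(=C)CC[C@@H]13 | intermediate
19 | methyl 20-acetoxy-12-iodo-13,14,15,16-tetranorlabd-8(17)-en-19-oate | COC(=O)[C@@]1(C)CCC[C@]2(COC(C)=O)[C@@H](CCI)C(=C)CC[C@@H]12 | intermediate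
20 | 3-bromofuran-2(5H)-one | O=C1OCC=C1Br | starting material
21 | [20-acetoxy-19-methoxy-19-oxo-13,14,15,16-tetranorlabd-8(17)-en-12-yl]zinc iodide | COC(=O)[C@@]1(C)CCC[C@]2(COC(C)=O)[C@@H](CC[Zn]I)C(=C)CC[C@@H]12 | intermediate
22 | methyl 20-acetoxylabda-8(17),13-dien-16,15-olid-19-oate (CNP0104712.1) | C=C1CC[C@@H]2[C@](COC(C)=O)(CCC[C@]2(C)C(=O)OC)[C@H]1CCC1=CCOC1=O | target

Total step count: 10. Longest linear sequence: 10 steps (from 1 and 2; 4, 7 and 20 enter as commercial partners).

Steps most likely to fail

1. Step 6. At 150 °C the endo preference may erode, so that exo addition gives the cis-fused ring A/ring B isomer, and bimolecular capture of the diene may compete. The fallback sets out from 10 and comes back at 14. Mannich base 10 is isolated by aqueous work-up after the first stage of step 5 and heated alone (toluene, high dilution, 150 °C). With the dienophile still masked as the amine, the cyclobutene should open to methyl (2Z)-6-{(4R)-3-[(dimethylamino)methyl]-2-oxooxan-4-yl}-2-ethenylhepta-2,6-dienoate F1. N-Methylation (MeI, THF, rt) should give the trimethylammonium iodide F2, and aq. NaHCO3 at 0 °C should release diene 13 in the cold. Me2AlCl (CH2Cl2, −78 to −20 °C) then promotes the intramolecular Diels–Alder reaction at low temperature, where the carbonyl-complexed endo transition state should dominate, to give 14.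

2. Step 7. Hydride may attack the lactone carbonyl in competition with conjugate addition, or the enolate may be quenched by proton transfer before C-alkylation. The fallback sets out from 14 and comes back at 16. Conjugate reduction with [(Ph3P)CuH]6 (toluene, rt, aqueous work-up) should give the saturated ester methyl 13,14,15,16,18-pentanorlabd-8(17)-en-20,12-olid-19-oate F3 as C4 epimers. LiN(iPr)2 in THF/DMPU at −78 °C then regenerates enolate 15 from this ester (the lactone has no α-hydrogen), and MeI gives 16 with the same α-face approach.

3. Step 9. Traces of HI may move the 8(17) double bond into the ring, or oxonium formation at the hindered ether may be sluggish. The fallback sets out from 16 and comes back at 19, so it bypasses steps 8 and 9. LiBH4 (THF, 0 °C) should reduce the lactone, and not the hindered C19 ester, to the diol methyl 12,20-dihydroxy-13,14,15,16-tetranorlabd-8(17)-en-19-oate F4. I2, PPh3 and imidazole (CH2Cl2, 0 °C) should convert only the unhindered C12 hydroxyl to give methyl 20-hydroxy-12-iodo-13,14,15,16-tetranorlabd-8(17)-en-19-oate F5. Immediate acetylation (Ac2O, DMAP, pyridine, 0 °C) gives 19 before the free C20 hydroxyl can lactonise onto C19.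

Further compounds
F1 | step 6 | methyl (2Z)-6-{(4R)-3-[(dimethylamino)methyl]-2-oxooxan-4-yl}-2-ethenylhepta-2,6-dienoate | CN(C)CC1C(=O)OCC[C@H]1C(=C)CC/C=C(/C=C)C(=O)OC
F2 | step 6 | trimethylammonium iodide of F1 | C[N+](C)(C)CC1C(=O)OCC[C@H]1C(=C)CC/C=C(/C=C)C(=O)OC.[I-]
F3 | step 7 | methyl 13,14,15,16,18-pentanorlabd-8(17)-en-20,12-olid-19-oate (C4 epimers) | COC(=O)C1CCC[C@]23C(=O)OCC[C@H]2C(=C)CC[C@@H]13
F4 | step 9 | methyl 12,20-dihydroxy-13,14,15,16-tetranorlabd-8(17)-en-19-oate | COC(=O)[C@@]1(C)CCC[C@]2(CO)[C@@H](CCO)C(=C)CC[C@@H]12
F5 | step 9 | methyl 20-hydroxy-12-iodo-13,14,15,16-tetranorlabd-8(17)-en-19-oate | COC(=O)[C@@]1(C)CCC[C@]2(CO)[C@@H](CCI)C(=C)CC[C@@H]12
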